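Start with a subtraction. In the eta run, which is this flask followed so far, 10.0 h shows 27.9% target and 51.3% other capture product, so 20.8% of the charge is unaccounted for. Take that as substrate still there.

| flask | substrate | first nucleophile | gas | remark | time |
|---|---|---|---|---|---|
| eta | 0.13 M | 0.13 M | 42 mM (held) | the very flask that is asked about, followed so far |  |
| zeta | 0.087 M | 0.13 M | 42 mM (held) | run made earlier |  |
| flask | 0.13 M | 0.130 M | 42 mM (held) |  | 20 h |

| run | time / h | target / % | other capture product / % |
|---|---|---|---|
| eta | 0.833 | 12.4 | 1.1 |
| eta | 1.33 | 16.7 | 2.9 |
| eta | 2.00 | 21.5 | 9.0 |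
| eta | 3.00 | 23.7 | 15.3 |
| eta | 4.00 | 24.0 | 22.4 |
| eta | 6.00 | 26.0 | 33.9 |
| eta | 10.0 | 27.9 | 51.3 |
| zeta | 0.417 | 8.5 | 0.2 |
| zeta | 1.33 | 16.7 | 4.7 |
| zeta | 2.50 | 24.1 | 10.7 |
| zeta | 3.00 | 26.7 | 15.2 |
| zeta | 5.00 | 28.8 | 28.7 |
| zeta | 6.00 | 28.6 | 36.2 |
| zeta | 8.00 | 26.3 | 45.7 |

(each reading ± 1 percentage point)

- the numbers in the tables scatter with a standard deviation of 1 percentage point
- at the start none of the gas is in solution

1. share of target in target plus other capture product at 10 min
2. share of target in target plus other capture product at 1.5 h
3. share of target in target plus other capture product at 20 h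
4. which of target and other capture product there is more of at 20 h

Bound the last share from above. At 10.0 h the share is 35.2%. Between 6.00 h and 10.0 h the new product was 9.84% target, which is less than that share. So the share is still falling, and 35.2% is a ceiling. Bound it from below. Suppose target stops growing and the whole charge ends as product: the share is then 27.9%.

Now tighten by counting turnovers. Read the rate of loss from the natural logarithm of substrate charged over substrate left. Eta gives 0.157 h⁻¹. Zeta, at its smaller charge, gives 0.159 h⁻¹ at 8.00 h. The two agree, so treat the loss as first order. Carried to 20 h, that makes 3.14 turnovers. This is the turnover count, that same logarithm at the asked time. It leaves 4.33% of the substrate, so the products sum to 95.7%.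

Let the substrate still to react split as it did in the last interval, and the ceiling drops to 30.9%. Readings scatter by 1 percentage point, so set the floor on the target reading at 6.00 h, which gives 27.2%.

The forecast says 98%, 78% and 30%, with other capture product ahead, its last share inside my bracket, on the ground that “a slow activation step appears to feed a common intermediate”.

The flask gives 97.0%, 77.3% and 27.9%, the last also inside, with other capture product ahead at 69.1% against 26.8% target.

    substrate ⇌ intermediate (K = 0.0150, k = 0.00380 min⁻¹)
    first nucleophile + intermediate → target (k = 9.60 M⁻¹ min⁻¹)
    second nucleophile + intermediate → other capture product (k = 17.0 M⁻¹ min⁻¹)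
    gas ⇌ second nucleophile, rate k4*(csat - [second nucleophile]) (kL = 0.0100 min⁻¹)
    first nucleophile → decomposed reagent (k = 0.00930 min⁻¹)

The count gave 4.33% substrate left and this flask holds 4.08%, while the neighbour flask, with a quarter of the first nucleophile, holds 4.85%, which is 3.03 turnovers, beside 10.6% target. Over 20 h, decomposition of first nucleophile taken alone makes 11.2 turnovers, more than the 3.14 of substrate, and in this flask at 10.0 h first nucleophile stands at 0.0747% of its own charge while substrate stands at 20.7%.

All runs are simulated on assumed constants.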